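Compound numbers used throughout: 1–20 as defined in the steps and in the compound list; 20 is the target.

## Analysis of the target

Target 20 is a single γ-butyrolactone (ring atoms O1, carbonyl C2, C3, C4, C5) with a 4-hydroxy-3-methoxybenzyl group on C3 and a hydroxy(3,4-dimethoxyphenyl)methyl group on C4. It has three contiguous stereocentres: C3 (R), C4 (R) and the exocyclic carbinol carbon (S). The C3 and C4 substituents are trans. The carbinol centre is related to C4 as in a syn aldol, if C5 is read as the acyl carbon and the C3 methylene as the α-substituent.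

The sensitive groups are the free phenol, the enolisable C3, and above all the electron-rich secondary benzylic alcohol. That alcohol ionises in acid (with ring closure onto the guaiacyl ring), is cleaved by hydrogenolysis, and its oxygen lies four atoms from the lactone carbonyl, so its alkoxide can take over the acyl group and give the isomeric five-membered lactone.

The hard part is the carbinol centre. It hangs on C4, the β-carbon, which no enolate of this lactone can reach. The trans benzyl group on C3 is routine by comparison.

The strategy rests on the four-carbon chain C2–C3–C4–C5. It is oxygenated at both ends, C2 at the acid level and C5 at the alcohol level. If these two oxidation levels are exchanged, C4 becomes an α-carbon and its substituent becomes an ordinary aldol residue. Lactone 1 offers exactly such a reversed lactone, with one extra carbon on its γ-position that can be cut away and one stereocentre that can relay its chirality before it is lost.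

## Retrosynthetic reasoning

**20 from 19.** Only the two O–Si bonds are cut. Both hydroxyls carry the same silyl group, so one buffered fluoride step ends the synthesis. A benzyl ether on the phenol is excluded, because its hydrogenolysis would endanger the benzylic C–O bond of the carbinol. The forward step must free the carbinol oxygen without ever making it an alkoxide next to the lactone.

**19 from 13 and 17.** The C3–CH2(aryl) bond is cut. C3 is the only enolisable carbon of 13, and the large silyloxy(aryl)methyl group on C4 should send the electrophile to the opposite face, which gives the trans arrangement. Bromide 17 is traced to 14 through 15 and 16 by protection, reduction and bromination.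

**13 from 12, and 12 from 10 through 11.** This is where the chain is turned around. The carbonyl carbon of 13 is traced to the lactol carbon of 12, then to the aldehyde carbon of 11, and then to the secondary carbinol carbon of the diol end of 10. In the forward sense the C4–C5 bond of the pentanetriol is broken and the ring O–C bond is formed. The CH2O carbon of 13 is the former carbonyl carbon of lactone 8, and the new carbonyl carbon is its former γ-carbon. The gain is that the C4 substituent of 13 can be introduced earlier at an α-position. The forward reaction must cleave only the 1,2-diol and must let only the primary hydroxyl close the ring. That is why the carbinol oxygen has to be a silyl ether at this point.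

**10 from 9, and 9 from 8.** The terminal diol is unmasked by removing the trityl group, and the open chain comes from hydride reduction of lactone 8. No stereocentre is touched. The reduction converts the old acyl carbon into the CH2OH that later becomes C5 of the final ring.

**8 from 7, 7 from 6, 6 from 5, and 5 from 2 and 3 through 4.** The bond between C3 of the first lactone and the carbinol carbon is cut as an aldol, because in 2 this carbon is α to the carbonyl. The two stereochemical tasks are deliberately separated.
- The ring centre is set in the C–C bond formation itself, under kinetic control, on the face of enolate 4 away from the trityloxymethyl group.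
- The carbinol centre is not trusted to the aldol, since the ring-locked enolate geometry favours the unwanted anti adduct. It is erased by oxidation to ketone 6 and set again by chelation-controlled hydride delivery to give the syn alcohol 7.
- Direct acylation of 4 to 6 would save a step. However, 6 would then form as its own enolate, and its ring centre would be fixed by a protonation and not by the direction of bond formation. The aldol detour costs one step and secures that centre.

**2 from 1.** Only the O–trityl bond is cut. The single stereocentre of the chiral-pool lactone 1 controls the first new centre in step 2 and is itself destroyed in step 8, after it has done its work.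

## Alternatives that were turned down

**Alternative 1:** carbene cyclopropanation followed by oxygen opening of the cyclopropane.
- Disconnection: the hydroxy lactone A3, which is the desilylated form of 13, is traced to the cyclopropane-fused lactone A2 by joining its α-carbon to the carbinol carbon on paper. A2 is cut at the α–β and α–carbinol bonds to the (Z)-cinnamyl diazoacetate A1.
- Forward key step: a chiral dirhodium carboxamidate such as Rh2(5R-MEPY)4 turns A1 into a rhodium carbene that adds across the tethered Z-alkene. This closes the lactone and the cyclopropane together, with the aryl group endo. An oxygen nucleophile then has to open the donor–acceptor cyclopropane at the benzylic carbon with inversion to reach A3, which joins the present route at 13 after silylation.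
- For: it is clearly shorter to the 13 stage and catalytic in the source of chirality. Intramolecular cyclopropanation of Z-allylic diazoacetates is among the most dependable asymmetric carbene reactions.
- Against: the carbinol configuration depends on a clean invertive substitution at a carbon whose cation is stabilised by two methoxy groups. Any ionisation of the cyclopropane bond before the nucleophile arrives would scramble that centre. The absolute configuration also rests on catalyst selectivity and not on a bought stereocentre.
- Comparison: Alternative 1 wins on step economy. The chosen route offers a carbinol centre set by hydride delivery inside a chelate and an absolute configuration fixed by the chiral pool.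

**Alternative 2:** lactone closure by a one-carbon aldehyde on a chiral keto acid.
- Disconnection: the keto lactone A5 is cut at the C4–C5 bond and at the ring O–C(=O) bond. This gives the keto acid A4 and a one-carbon aldehyde.
- Forward key step: the salt of A4 adds to the one-carbon aldehyde at the CH2 group next to the aryl ketone. On acidification the new CH2OH lactonises onto the carboxyl group. The C4 centre, now α to the ketone, should settle trans to the benzyl group.
- For: it is the most convergent plan, with both aryl groups in place before the ring exists. The ring-forming step is a simple aldol–lactonisation, and trans is reached under thermodynamic control.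
- Against: A4 must first be made enantiopure. The hydroxymethylation can add twice at the activated CH2. The carbinol must be created last by reducing a ketone whose only control element is the adjacent, enolisable C4. The benzyl ether must finally be hydrogenolysed next to a benzylic alcohol that is itself prone to hydrogenolysis.
- Comparison: Alternative 2 is stronger in convergence and step count. The chosen route fixes and protects the carbinol centre before the second aryl unit arrives and ends with fluoride instead of hydrogen.

**Alternative 3:** alkoxycarbonyl radical cyclisation.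
- Disconnection: the bis-silyl ether A7, which is identical with 19, is cut at the C2–C3 bond to the Se-phenyl selenocarbonate A6 of a homoallylic alcohol carrying a styrene.
- Forward key step: a tin hydride removes the phenylselanyl group. The alkoxycarbonyl radical closes 5-exo-trig onto the styrene, and the benzylic radical takes up hydrogen. This forms the carbonyl–C3 bond, the ring and the C3 centre in one step.
- For: the step is neutral, needs no enolate and no labile benzylic bromide, and delivers the same penultimate compound, so the endgame is shared.
- Against: the open-chain precursor A6 must already carry the carbinol and the allylic centre in the correct relative and absolute sense, together with the styrene. That is at least as long as the way to 13. The trans outcome depends on a conformational preference in the ring-closing transition state and not on attack anti to a large group. Stoichiometric tin and selenium are required, and the radical can be reduced before it cyclises.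
- Comparison: Alternative 3 is equal on the final bond and arguably gentler. The chosen route offers two substrate-controlled stereochemical steps from one cheap centre and a C3 alkylation whose facial bias is steric and large.

Key step: step 8

Remark on the chemistry: the carbinol carbon of 5 and the anomeric carbon of 12 are left undefined in the SMILES. Both are mixtures that converge in the step that follows (step 3 and step 9).

## Route

Step 1
Reactants: 1 (S)-5-(hydroxymethyl)dihydrofuran-2(3H)-one
Product: 2 (S)-5-[(trityloxy)methyl]dihydrofuran-2(3H)-one
Conditions: Ph3CCl, pyridine, DMAP (cat.), rt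
Reagents that add atoms: trityl chloride, ClC(c1ccccc1)(c1ccccc1)c1ccccc1
Why: Tritylation of the primary alcohol through the trityl cation trapped by the base; the stereocentre is not involved, and the very large ether will shield one face of the lactone enolate in step 2.

Step 2
Reactants: 2 (S)-5-[(trityloxy)methyl]dihydrofuran-2(3H)-one; 3 3,4-dimethoxybenzaldehyde
Product: 5 (3S,5S)-3-[hydroxy(3,4-dimethoxyphenyl)methyl]-5-[(trityloxy)methyl]dihydrofuran-2(3H)-one (both carbinol epimers), via lithium lactone enolate 4 (not isolated)
Conditions: LiN(iPr)2, THF, −78 °C; then 3, −78 °C; AcOH quench at −78 °C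
Reagents that add atoms: none
Why: Kinetic lithium enolate aldol addition: the aldehyde should reach the planar enolate 4 on the face opposite the trityloxymethyl group, which sets the ring centre trans to C5 (3S). The carbinol centre is not controlled (the ring-locked enolate geometry favours the anti adduct in a Zimmerman–Traxler chair), and both epimers are carried on because step 3 erases that centre; the cold quench prevents retro-aldol equilibration.

Step 3
Reactants: 5 (3S,5S)-3-[hydroxy(3,4-dimethoxyphenyl)methyl]-5-[(trityloxy)methyl]dihydrofuran-2(3H)-one (both carbinol epimers)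
Product: 6 (3S,5S)-3-(3,4-dimethoxybenzoyl)-5-[(trityloxy)methyl]dihydrofuran-2(3H)-one
Conditions: Dess–Martin periodinane, CH2Cl2, 0 °C to rt, no base; filtration through Celite, crude 6 used at once
Reagents that add atoms: none
Why: Dess–Martin oxidation of the secondary benzylic alcohol, so that both epimers of 5 converge on one ketone. C3 now lies between two carbonyl groups, so 6 is made without base and reduced immediately, before enolisation can disturb the centre set in step 2.

Step 4
Reactants: 6 (3S,5S)-3-(3,4-dimethoxybenzoyl)-5-[(trityloxy)methyl]dihydrofuran-2(3H)-one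
Product: 7 (3S,5S)-3-[(S)-hydroxy(3,4-dimethoxyphenyl)methyl]-5-[(trityloxy)methyl]dihydrofuran-2(3H)-one
Conditions: Zn(BH4)2, Et2O, −20 to 0 °C
Reagents that add atoms: none
Why: Chelation-controlled reduction of an α-substituted β-keto ester: zinc bridges the ketone and lactone carbonyl oxygens, which holds the aroyl group in one rotamer. Hydride should then enter the ketone on the side of the C3 hydrogen, away from the ring methylene, giving the syn hydroxy lactone with the (S) carbinol; the lactone is not reduced by this reagent in the cold.

Step 5
Reactants: 7 (3S,5S)-3-[(S)-hydroxy(3,4-dimethoxyphenyl)methyl]-5-[(trityloxy)methyl]dihydrofuran-2(3H)-one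
Product: 8 (3S,5S)-3-[(S)-(tert-butyldimethylsilyloxy)(3,4-dimethoxyphenyl)methyl]-5-[(trityloxy)methyl]dihydrofuran-2(3H)-one
Conditions: TBSOTf, 2,6-lutidine, CH2Cl2, −78 to 0 °C
Reagents that add atoms: tert-butyldimethylsilyl triflate, CC(C)(C)[Si](C)(C)OS(=O)(=O)C(F)(F)F
Why: Silylation of a hindered secondary alcohol with a silyl triflate and a hindered base, which keeps the medium free of acid for the trityl ether. The silyl ether protects the carbinol from hydride and, more importantly, removes it as a nucleophile for the aldehyde formed in step 8.

Step 6
Reactants: 8 (3S,5S)-3-[(S)-(tert-butyldimethylsilyloxy)(3,4-dimethoxyphenyl)methyl]-5-[(trityloxy)methyl]dihydrofuran-2(3H)-one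
Product: 9 (2R,4S)-2-[(S)-(tert-butyldimethylsilyloxy)(3,4-dimethoxyphenyl)methyl]-5-(trityloxy)pentane-1,4-diol
Conditions: LiAlH4, THF, 0 °C; aqueous NaOH work-up
Reagents that add atoms: none
Why: Hydride reduction of the lactone to the 1,4-diol; the old acyl carbon becomes the CH2OH that will be C5 of the final ring, and no stereocentre is touched. The low temperature is chosen to suppress a 1,3-shift of the silyl group to the new primary alkoxide.

Step 7
Reactants: 9 (2R,4S)-2-[(S)-(tert-butyldimethylsilyloxy)(3,4-dimethoxyphenyl)methyl]-5-(trityloxy)pentane-1,4-diol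
Product: 10 (2R,4S)-2-[(S)-(tert-butyldimethylsilyloxy)(3,4-dimethoxyphenyl)methyl]pentane-1,4,5-triol
Conditions: H2 (1 atm), 10% Pd/C, EtOAc, rt
Reagents that add atoms: none
Why: Hydrogenolysis of the trityl ether to triphenylmethane in a neutral, non-protic solvent; it avoids the acid that would ionise the electron-rich benzylic silyl ether. The secondary benzylic silyl ether should be much slower to cleave on palladium when no acid is present.

Step 8
Reactants: 10 (2R,4S)-2-[(S)-(tert-butyldimethylsilyloxy)(3,4-dimethoxyphenyl)methyl]pentane-1,4,5-triol
Product: 12 (4R)-4-[(S)-(tert-butyldimethylsilyloxy)(3,4-dimethoxyphenyl)methyl]tetrahydrofuran-2-ol (both anomers), via γ-hydroxy aldehyde 11 (not isolated)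
Conditions: NaIO4, NaHCO3, THF–H2O, 0 °C to rt
Reagents that add atoms: none
Why: Periodate condenses with the vicinal 4,5-diol of 10 to a five-membered cyclic periodate ester, which fragments with cleavage of the C4–C5 bond to formaldehyde and the γ-hydroxy aldehyde 11 (Malaprade glycol cleavage), the iodine ending as iodate. In 11 the primary hydroxyl lies four atoms from the aldehyde carbon and adds to it at once in a 5-exo-trig closure, which forms the ring O–C bond and gives lactol 12. The closest known reaction type is the periodate cleavage of 1,2,5-triols to 2-hydroxytetrahydrofurans, the standard way of turning γ-(hydroxymethyl)butyrolactones end-for-end. The only new stereocentre is the anomeric carbon; it equilibrates through ring–chain tautomerism, is not controlled and disappears in step 9. The centres that matter are not at risk: the carbon next to the aldehyde is a CH2 group, so neither C4 of 12 nor the carbinol carbon can epimerise, while the centre bought with 1, having directed step 2, becomes the sp2 aldehyde carbon. The step needs chemoselectivity and one regiochemical decision: 10 holds a single 1,2-diol (the primary hydroxyl is 1,4-related to it and the third oxygen is a silyl ether), and the silyl group on the carbinol oxygen leaves the primary hydroxyl as the only nucleophile, which matters because a free carbinol hydroxyl would be equally well placed for a five-membered lactol. Bicarbonate keeps the medium near neutral for the silyl ether, and the dimethoxyphenyl ring, having no free phenol, should not be attacked by periodate.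

Step 9
Reactants: 12 (4R)-4-[(S)-(tert-butyldimethylsilyloxy)(3,4-dimethoxyphenyl)methyl]tetrahydrofuran-2-ol (both anomers)
Product: 13 (4R)-4-[(S)-(tert-butyldimethylsilyloxy)(3,4-dimethoxyphenyl)methyl]dihydrofuran-2(3H)-one
Conditions: Ag2CO3 on Celite, benzene, reflux
Reagents that add atoms: none
Why: Fétizon oxidation of a lactol to the lactone on a neutral heterogeneous oxidant; both anomers converge. No other free hydroxyl is present, and C4 is β to the new carbonyl and cannot epimerise.

Step 10
Reactants: 14 vanillin (4-hydroxy-3-methoxybenzaldehyde)
Product: 15 4-(tert-butyldimethylsilyloxy)-3-methoxybenzaldehyde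
Conditions: TBSCl, imidazole, DMF, rt
Reagents that add atoms: tert-butyldimethylsilyl chloride, CC(C)(C)[Si](C)(C)Cl
Why: Standard silylation of a phenol; the silyl ether is chosen so that the phenol and the carbinol can be freed together by fluoride at the end.

Step 11
Reactants: 15 4-(tert-butyldimethylsilyloxy)-3-methoxybenzaldehyde
Product: 16 [4-(tert-butyldimethylsilyloxy)-3-methoxyphenyl]methanol
Conditions: NaBH4, EtOH, 0 °C
Reagents that add atoms: none
Why: Borohydride reduction of the aryl aldehyde; the short reaction time in the cold should spare the aryl silyl ether.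

Step 12
Reactants: 16 [4-(tert-butyldimethylsilyloxy)-3-methoxyphenyl]methanol
Product: 17 [4-(bromomethyl)-2-methoxyphenoxy](tert-butyl)dimethylsilane
Conditions: PPh3, CBr4, CH2Cl2, 0 °C; used without storage
Reagents that add atoms: carbon tetrabromide, BrC(Br)(Br)Br
Why: Appel bromination under neutral conditions, which suits an acid-sensitive, electron-rich benzylic system; the bromide is taken into step 13 directly.

Step 13
Reactants: 13 (4R)-4-[(S)-(tert-butyldimethylsilyloxy)(3,4-dimethoxyphenyl)methyl]dihydrofuran-2(3H)-one; 17 [4-(bromomethyl)-2-methoxyphenoxy](tert-butyl)dimethylsilane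
Product: 19 (3R,4R)-3-[4-(tert-butyldimethylsilyloxy)-3-methoxybenzyl]-4-[(S)-(tert-butyldimethylsilyloxy)(3,4-dimethoxyphenyl)methyl]dihydrofuran-2(3H)-one, via lithium lactone enolate 18 (not isolated)
Conditions: LiN(SiMe3)2, THF, −78 °C; then 17, DMPU, −78 to −40 °C
Reagents that add atoms: none
Why: Kinetic enolate alkylation (SN2 on a benzylic bromide) of a β-substituted γ-butyrolactone; C3 is the only enolisable position. The bromide should approach anti to the large C4 substituent, giving the trans (3R) product; one equivalent of base in the cold limits proton exchange and double alkylation.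

Step 14
Reactants: 19 (3R,4R)-3-[4-(tert-butyldimethylsilyloxy)-3-methoxybenzyl]-4-[(S)-(tert-butyldimethylsilyloxy)(3,4-dimethoxyphenyl)methyl]dihydrofuran-2(3H)-one
Product: 20 (3R,4R)-4-[(S)-(3,4-dimethoxyphenyl)(hydroxy)methyl]-3-(4-hydroxy-3-methoxybenzyl)dihydrofuran-2(3H)-one
Conditions: Bu4NF, AcOH (1:1), THF, 0 °C to rt
Reagents that add atoms: none
Why: Fluoride-induced cleavage of both silyl ethers, buffered with acetic acid so that the carbinol oxygen is protonated as it is freed and cannot attack the lactone carbonyl or cause epimerisation at C3. The medium is also far too weakly acidic to ionise the benzylic C–O bond.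

## Compound list

1 | (S)-5-(hydroxymethyl)dihydrofuran-2(3H)-one | O=C1CC[C@@H](CO)O1 | starting material
2 | (S)-5-[(trityloxy)methyl]dihydrofuran-2(3H)-one | O=C1CC[C@@H](COC(c2ccccc2)(c2ccccc2)c2ccccc2)O1 | intermediate
3 | 3,4-dimethoxybenzaldehyde | COc1ccc(C=O)cc1OC | starting material
4 | lithium enolate of 2 | [Li]OC1=CC[C@@H](COC(c2ccccc2)(c2ccccc2)c2ccccc2)O1 | intermediate (not isolated)
5 | (3S,5S)-3-[hydroxy(3,4-dimethoxyphenyl)methyl]-5-[(trityloxy)methyl]dihydrofuran-2(3H)-one, both carbinol epimers | O=C1[C@H](C(O)c2ccc(OC)c(OC)c2)C[C@@H](COC(c2ccccc2)(c2ccccc2)c2ccccc2)O1 | intermediate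
6 | (3S,5S)-3-(3,4-dimethoxybenzoyl)-5-[(trityloxy)methyl]dihydrofuran-2(3H)-one | O=C1[C@H](C(=O)c2ccc(OC)c(OC)c2)C[C@@H](COC(c2ccccc2)(c2ccccc2)c2ccccc2)O1 | intermediate
7 | (3S,5S)-3-[(S)-hydroxy(3,4-dimethoxyphenyl)methyl]-5-[(trityloxy)methyl]dihydrofuran-2(3H)-one | O=C1[C@H]([C@H](O)c2ccc(OC)c(OC)c2)C[C@@H](COC(c2ccccc2)(c2ccccc2)c2ccccc2)O1 | intermediate
8 | (3S,5S)-3-[(S)-(tert-butyldimethylsilyloxy)(3,4-dimethoxyphenyl)methyl]-5-[(trityloxy)methyl]dihydrofuran-2(3H)-one | O=C1[C@H]([C@H](O[Si](C)(C)C(C)(C)C)c2ccc(OC)c(OC)c2)C[C@@H](COC(c2ccccc2)(c2ccccc2)c2ccccc2)O1 | intermediate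
9 | (2R,4S)-2-[(S)-(tert-butyldimethylsilyloxy)(3,4-dimethoxyphenyl)methyl]-5-(trityloxy)pentane-1,4-diol | OC[C@@H](C[C@H](O)COC(c1ccccc1)(c1ccccc1)c1ccccc1)[C@H](O[Si](C)(C)C(C)(C)C)c1ccc(OC)c(OC)c1 | intermediate
10 | (2R,4S)-2-[(S)-(tert-butyldimethylsilyloxy)(3,4-dimethoxyphenyl)methyl]pentane-1,4,5-triol | OC[C@@H](C[C@H](O)CO)[C@H](O[Si](C)(C)C(C)(C)C)c1ccc(OC)c(OC)c1 | intermediate
11 | (3R)-3-[(S)-(tert-butyldimethylsilyloxy)(3,4-dimethoxyphenyl)methyl]-4-hydroxybutanal | OC[C@@H](CC=O)[C@H](O[Si](C)(C)C(C)(C)C)c1ccc(OC)c(OC)c1 | intermediate (not isolated)
12 | (4R)-4-[(S)-(tert-butyldimethylsilyloxy)(3,4-dimethoxyphenyl)methyl]tetrahydrofuran-2-ol, both anomers | OC1C[C@H](CO1)[C@H](O[Si](C)(C)C(C)(C)C)c1ccc(OC)c(OC)c1 | intermediate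
13 | (4R)-4-[(S)-(tert-butyldimethylsilyloxy)(3,4-dimethoxyphenyl)methyl]dihydrofuran-2(3H)-one | O=C1C[C@H](CO1)[C@H](O[Si](C)(C)C(C)(C)C)c1ccc(OC)c(OC)c1 | intermediate
14 | vanillin (4-hydroxy-3-methoxybenzaldehyde) | COc1cc(C=O)ccc1O | starting material
15 | 4-(tert-butyldimethylsilyloxy)-3-methoxybenzaldehyde | COc1cc(C=O)ccc1O[Si](C)(C)C(C)(C)C | intermediate
16 | [4-(tert-butyldimethylsilyloxy)-3-methoxyphenyl]methanol | COc1cc(CO)ccc1O[Si](C)(C)C(C)(C)C | intermediate
17 | [4-(bromomethyl)-2-methoxyphenoxy](tert-butyl)dimethylsilane | COc1cc(CBr)ccc1O[Si](C)(C)C(C)(C)C | intermediate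
18 | lithium enolate of 13 | [Li]OC1=C[C@H](CO1)[C@H](O[Si](C)(C)C(C)(C)C)c1ccc(OC)c(OC)c1 | intermediate (not isolated)
19 | (3R,4R)-3-[4-(tert-butyldimethylsilyloxy)-3-methoxybenzyl]-4-[(S)-(tert-butyldimethylsilyloxy)(3,4-dimethoxyphenyl)methyl]dihydrofuran-2(3H)-one | COc1cc(C[C@H]2C(=O)OC[C@@H]2[C@H](O[Si](C)(C)C(C)(C)C)c2ccc(OC)c(OC)c2)ccc1O[Si](C)(C)C(C)(C)C | intermediate
20 | (3R,4R)-4-[(S)-(3,4-dimethoxyphenyl)(hydroxy)methyl]-3-(4-hydroxy-3-methoxybenzyl)dihydrofuran-2(3H)-one | COc1cc(C[C@H]2C(=O)OC[C@@H]2[C@H](O)c2ccc(OC)c(OC)c2)ccc1O | target

## Step count and least certain steps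

Total: 14 steps. Longest linear sequence: 11 steps (steps 1–9, 13 and 14, from 1). The bromide branch is 3 steps (10–12) before it joins.

**Step 8 (key step).**
- What may go wrong: the γ-hydroxy aldehyde 11 may not come to rest as monomeric 12. Ring–chain equilibration leaves free aldehyde, which can form acetals with the formaldehyde released or with a second lactol molecule. A 1,3-shift of the silyl group to the primary oxygen, in 10 or in 11, would also let the carbinol oxygen close the ring in place of the primary one.
- Fallback, from 9 back to 13: the ring is closed at the acid level and not at the aldehyde level. The primary hydroxyl of 9 is acetylated selectively (AcCl, 2,4,6-collidine, CH2Cl2, −78 °C) to (2R,4S)-2-[(S)-(tert-butyldimethylsilyloxy)(3,4-dimethoxyphenyl)methyl]-4-hydroxy-5-(trityloxy)pentyl acetate F1. Hydrogenolysis as in step 7 gives (2R,4S)-2-[(S)-(tert-butyldimethylsilyloxy)(3,4-dimethoxyphenyl)methyl]-4,5-dihydroxypentyl acetate F2. NaIO4 cleaves this to (2R)-2-[(S)-(tert-butyldimethylsilyloxy)(3,4-dimethoxyphenyl)methyl]-4-oxobutyl acetate F3, an aldehyde that cannot cyclise. Pinnick oxidation (NaClO2, NaH2PO4, 2-methyl-2-butene) gives (3R)-4-acetoxy-3-[(S)-(tert-butyldimethylsilyloxy)(3,4-dimethoxyphenyl)methyl]butanoic acid F4. K2CO3 in MeOH at 0 °C removes the acetate to give (3R)-3-[(S)-(tert-butyldimethylsilyloxy)(3,4-dimethoxyphenyl)methyl]-4-hydroxybutanoic acid F5 as its salt, and acidification to about pH 4 should lactonise it to 13.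

**Step 4 (with the ketone made in step 3).**
- What may go wrong: enolisation of the 1,3-dicarbonyl 6 may scramble the ring centre before hydride arrives, and incomplete chelation would lower the facial selectivity at the ketone.
- Fallback, from 5 back to 7: the ketone is left out altogether. The two carbinol epimers of 5 are diastereomeric alcohols and should separate by chromatography. The syn epimer is 7 itself and is carried into step 5. Its ring centre was set by the kinetic aldol and is never made labile. The cost is the anti share of the aldol, which is set aside.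

**Step 7.**
- What may go wrong: the trityl ether may be cleaved only slowly on palladium, and prolonged exposure invites hydrogenolysis of the benzylic C–O bond of the electron-rich silyl ether.
- Fallback, from 1 back to 10: the side arm is carried as an ester that the hydride of step 6 removes, so no hydrogenolysis is needed. Lactone 1 is acylated (pivaloyl chloride, pyridine) to [(2S)-5-oxotetrahydrofuran-2-yl]methyl pivalate F6. The aldol with 3 as in step 2 gives [(2S,4S)-4-[hydroxy(3,4-dimethoxyphenyl)methyl]-5-oxotetrahydrofuran-2-yl]methyl pivalate F7 as carbinol epimers. Dess–Martin oxidation gives [(2S,4S)-4-(3,4-dimethoxybenzoyl)-5-oxotetrahydrofuran-2-yl]methyl pivalate F8. Zn(BH4)2 gives [(2S,4S)-4-[(S)-hydroxy(3,4-dimethoxyphenyl)methyl]-5-oxotetrahydrofuran-2-yl]methyl pivalate F9. TBSOTf and 2,6-lutidine give [(2S,4S)-4-[(S)-(tert-butyldimethylsilyloxy)(3,4-dimethoxyphenyl)methyl]-5-oxotetrahydrofuran-2-yl]methyl pivalate F10. Excess LiAlH4 then reduces lactone and pivalate together to 10. The smaller side arm is expected to shield the enolate face less well, so minor ring epimers would have to be removed at the F9 stage.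

**Step 14.**
- What may go wrong: the benzylic silyl ether is hindered and may need forcing. If the carbinol oxygen is then present as an alkoxide, acyl transfer to it would give the isomeric lactone. Stronger acid would instead ionise the benzylic C–O bond, with ring closure onto the guaiacyl ring.
- Fallback, from 19 to 20: the two silyl ethers are removed one at a time by reagents matched to each. KHF2 in MeOH at rt cleaves only the aryl silyl ether and gives (3R,4R)-4-[(S)-(tert-butyldimethylsilyloxy)(3,4-dimethoxyphenyl)methyl]-3-(4-hydroxy-3-methoxybenzyl)dihydrofuran-2(3H)-one F11. HF·pyridine in THF with added pyridine at 0 °C then removes the alkyl silyl ether under conditions where the carbinol is never an alkoxide, giving 20.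

## Further compounds

F1 | step 8 | (2R,4S)-2-[(S)-(tert-butyldimethylsilyloxy)(3,4-dimethoxyphenyl)methyl]-4-hydroxy-5-(trityloxy)pentyl acetate | CC(=O)OC[C@@H](C[C@H](O)COC(c1ccccc1)(c1ccccc1)c1ccccc1)[C@H](O[Si](C)(C)C(C)(C)C)c1ccc(OC)c(OC)c1
F2 | step 8 | (2R,4S)-2-[(S)-(tert-butyldimethylsilyloxy)(3,4-dimethoxyphenyl)methyl]-4,5-dihydroxypentyl acetate | CC(=O)OC[C@@H](C[C@H](O)CO)[C@H](O[Si](C)(C)C(C)(C)C)c1ccc(OC)c(OC)c1
F3 | step 8 | (2R)-2-[(S)-(tert-butyldimethylsilyloxy)(3,4-dimethoxyphenyl)methyl]-4-oxobutyl acetate | CC(=O)OC[C@@H](CC=O)[C@H](O[Si](C)(C)C(C)(C)C)c1ccc(OC)c(OC)c1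
F4 | step 8 | (3R)-4-acetoxy-3-[(S)-(tert-butyldimethylsilyloxy)(3,4-dimethoxyphenyl)methyl]butanoic acid | CC(=O)OC[C@@H](CC(=O)O)[C@H](O[Si](C)(C)C(C)(C)C)c1ccc(OC)c(OC)c1
F5 | step 8 | (3R)-3-[(S)-(tert-butyldimethylsilyloxy)(3,4-dimethoxyphenyl)methyl]-4-hydroxybutanoic acid | OC[C@@H](CC(=O)O)[C@H](O[Si](C)(C)C(C)(C)C)c1ccc(OC)c(OC)c1
F0 | step 4 | none | none
F6 | step 7 | [(2S)-5-oxotetrahydrofuran-2-yl]methyl pivalate | O=C1CC[C@@H](COC(=O)C(C)(C)C)O1
F7 | step 7 | [(2S,4S)-4-[hydroxy(3,4-dimethoxyphenyl)methyl]-5-oxotetrahydrofuran-2-yl]methyl pivalate, both carbinol epimers | O=C1[C@H](C(O)c2ccc(OC)c(OC)c2)C[C@@H](COC(=O)C(C)(C)C)O1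
F8 | step 7 | [(2S,4S)-4-(3,4-dimethoxybenzoyl)-5-oxotetrahydrofuran-2-yl]methyl pivalate | O=C1[C@H](C(=O)c2ccc(OC)c(OC)c2)C[C@@H](COC(=O)C(C)(C)C)O1
F9 | step 7 | [(2S,4S)-4-[(S)-hydroxy(3,4-dimethoxyphenyl)methyl]-5-oxotetrahydrofuran-2-yl]methyl pivalate | O=C1[C@H]([C@H](O)c2ccc(OC)c(OC)c2)C[C@@H](COC(=O)C(C)(C)C)O1
F10 | step 7 | [(2S,4S)-4-[(S)-(tert-butyldimethylsilyloxy)(3,4-dimethoxyphenyl)methyl]-5-oxotetrahydrofuran-2-yl]methyl pivalate | O=C1[C@H]([C@H](O[Si](C)(C)C(C)(C)C)c2ccc(OC)c(OC)c2)C[C@@H](COC(=O)C(C)(C)C)O1
F11 | step 14 | (3R,4R)-4-[(S)-(tert-butyldimethylsilyloxy)(3,4-dimethoxyphenyl)methyl]-3-(4-hydroxy-3-methoxybenzyl)dihydrofuran-2(3H)-one | COc1cc(C[C@H]2C(=O)OC[C@@H]2[C@H](O[Si](C)(C)C(C)(C)C)c2ccc(OC)c(OC)c2)ccc1O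
A1 | alternative 1 | (Z)-3-(3,4-dimethoxyphenyl)prop-2-en-1-yl 2-diazoacetate | [N-]=[N+]=CC(=O)OC/C=C\c1ccc(OC)c(OC)c1
A2 | alternative 1 | cis-fused 6-endo-(3,4-dimethoxyphenyl)-3-oxabicyclo[3.1.0]hexan-2-one, single enantiomer | O=C1OC[C@@H]2[C@H](c3ccc(OC)c(OC)c3)[C@H]12
A3 | alternative 1 | (4R)-4-[(S)-hydroxy(3,4-dimethoxyphenyl)methyl]dihydrofuran-2(3H)-one | O=C1C[C@H](CO1)[C@H](O)c1ccc(OC)c(OC)c1
A4 | alternative 2 | (R)-2-[4-(benzyloxy)-3-methoxybenzyl]-4-(3,4-dimethoxyphenyl)-4-oxobutanoic acid | O=C(c1ccc(OC)c(OC)c1)C[C@H](C(=O)O)Cc1ccc(OCc2ccccc2)c(OC)c1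
A5 | alternative 2 | (3R,4R)-3-[4-(benzyloxy)-3-methoxybenzyl]-4-(3,4-dimethoxybenzoyl)dihydrofuran-2(3H)-one | O=C1OC[C@H](C(=O)c2ccc(OC)c(OC)c2)[C@H]1Cc1ccc(OCc2ccccc2)c(OC)c1
A6 | alternative 3 | O-[(2R,3E)-2-[(S)-(tert-butyldimethylsilyloxy)(3,4-dimethoxyphenyl)methyl]-4-[4-(tert-butyldimethylsilyloxy)-3-methoxyphenyl]but-3-en-1-yl] Se-phenyl selenocarbonate (E geometry assumed) | O=C([Se]c1ccccc1)OC[C@@H](/C=C/c1ccc(O[Si](C)(C)C(C)(C)C)c(OC)c1)[C@H](O[Si](C)(C)C(C)(C)C)c1ccc(OC)c(OC)c1
A7 | alternative 3 | (3R,4R)-3-[4-(tert-butyldimethylsilyloxy)-3-methoxybenzyl]-4-[(S)-(tert-butyldimethylsilyloxy)(3,4-dimethoxyphenyl)methyl]dihydrofuran-2(3H)-one (identical with 19) | COc1cc(C[C@H]2C(=O)OC[C@@H]2[C@H](O[Si](C)(C)C(C)(C)C)c2ccc(OC)c(OC)c2)ccc1O[Si](C)(C)C(C)(C)C
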